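## Retrosynthetic overview

1. Endgame: the target comes from chlorolactone 30 by desilylation, MnO2 oxidation at C12 and triacetylation. C6–Cl, C7–O and the γ-lactone (O–C7–C8–C17–C19) come from a (6Z)-C6=C7 alkene through C8–OH-directed epoxidation, syn HCl opening and lactonisation. C8–C17 comes from a propionate aldol on a C8 ketone, and O3/O2 from a C2=C3 silyl enol ether.
2. Key disconnection: the C3–C4–C5(=C16)–C6 "isoprene" segment of the ten-membered ring C1–C10 is cut out. What remains is a eudesmane-type trans-decalin: ring A plus six-membered ring B (C1, C2, C7, C8, C9, C10) with an extra bond C2–C7. In the forward direction a propargyl Claisen/allenyl siloxy-Cope cascade forms C6–C7 and C4–C5, breaks O–C16 and C2–C7, and enlarges ring B (6) to the carbocycle (10) with C5=C16 in place.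
3. Ring B comes from an intramolecular Claisen condensation (C7 to C2) of a methyl ketone and an ester held trans on ring A. C8 and C7 come from 1-ethoxyvinyllithium, and C9 from a Felkin–Anh reduction.
4. Ring A (C1, C10–C14) comes from the endo, "ortho" Diels–Alder reaction of (E)-piperylene with ethyl (E)-2-methyl-4-oxobut-2-enoate. This sets C1, C10 and C11, and the E-alkene gives the trans ring fusion. Selenolactonisation then moves the alkene to C13=C14 and puts oxygen on C12.
5. Ring order: A, then a temporary C9/C12 lactone, then B, then the ten-membered ring (B is consumed), then the γ-lactone.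

Key step: step 12

Remark (numbering): briarane numbering of the target is used for all intermediates. Ring A is C1, C10–C14, with C15 on C1, C16 on C5, C18 on C17 and C20 on C11. β is the face of ring A that carries C15.

Assumption: the oxazaborolidinium catalyst of step 3 is taken as the enantiomer that gives 6, and should follow the usual formyl C–H···O binding model with this β,β-disubstituted enal.

## Route

Step 1
Reactants: 1 2,2-dimethoxyacetaldehyde; 2 ethyl 2-(triphenylphosphoranylidene)propanoate
Product: 3 ethyl (E)-4,4-dimethoxy-2-methylbut-2-enoate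
Conditions: CH2Cl2, rt
Reagents that add atoms: none
Why: Wittig olefination with a stabilised α-branched ylide should give the (E)-enoate (CO2Et trans to the acetal carbon), which is the later trans C2/C9 relationship.

Step 2
Reactants: 3 ethyl (E)-4,4-dimethoxy-2-methylbut-2-enoate
Product: 4 ethyl (E)-2-methyl-4-oxobut-2-enoate
Conditions: Amberlyst-15, acetone/H2O, rt
Reagents that add atoms: water, O
Why: Acid-catalysed acetal hydrolysis should free the conjugated (E)-enal without touching the ester; no stereocentre is formed.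

Step 3
Reactants: 4 ethyl (E)-2-methyl-4-oxobut-2-enoate; 5 (E)-penta-1,3-diene
Product: 6 ring-A aldehyde ester (ethyl 6-formyl-1,5-dimethylcyclohex-3-ene-1-carboxylate; C15 β, CO2Et = C2 α, CHO = C9 β, H10 α, C20 β, C12=C13)
Conditions: oxazaborolidinium triflimide [from α,α-diphenylprolinol, o-tolylboronic acid, Tf2NH] (15 mol %, enantiomer giving the (1S,10S,11S) adduct), CH2Cl2, −78 → −40 °C
Reagents that add atoms: none
Why: In this enantioselective Lewis-acid-catalysed Diels–Alder reaction the boron-bound formyl group makes C1 the electrophilic β-carbon, so the CH2 terminus of the diene bonds to C1 ("ortho" rule), suprafacial addition to the (E)-alkene puts C2 and C9 trans (C15 β, H10 α), the endo-formyl transition state puts the C11 methyl cis to C9, and the catalyst shields one enal face to fix the absolute configuration.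

Step 4
Reactants: 6 ring-A aldehyde ester
Product: 7 ring-A acid ester (C9 = CO2H)
Conditions: NaClO2, NaH2PO4, 2-methylbut-2-ene, t-BuOH/H2O, 0 °C
Reagents that add atoms: sodium chlorite, [Na+].[O-]Cl=O
Why: Pinnick oxidation is mild enough to leave the C10 stereocentre and the C12=C13 alkene (protected by the HOCl scavenger) untouched.

Step 5
Reactants: 7 ring-A acid ester
Product: 9 unsaturated bicyclic lactone (C9(=O)–O–C12 on the β face, C13=C14), via phenylselenolactone 8 (not isolated)
Conditions: PhSeCl, Et3N, CH2Cl2, −78 °C; then 30 % H2O2, pyridine, 0 °C → rt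
Reagents that add atoms: none
Why: In this phenylselenolactonisation/selenoxide syn-elimination the β-oriented C9 carboxylate attacks C12 (γ-lactone, anti to selenium on C13), which sets C12–O β, and the selenoxide eliminates away from oxygen towards C14, so oxygen lands on C12 and the alkene on C13=C14 without C11 ever being α to a carbonyl.

Step 6
Reactants: 9 unsaturated bicyclic lactone; 10 ethyl vinyl ether
Product: 11 α-ethoxy enone (C9(=O)–C8(OEt)=C7H2, free C12 β-OH)
Conditions: 10, t-BuLi, THF, −78 → 0 °C; then 9, THF, −78 °C; aq NH4Cl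
Reagents that add atoms: none
Why: Acyl substitution of the strained allylic lactone by an α-alkoxyvinyllithium (acyl anion equivalent) should stop at the lactol alkoxide stage, and the ester on quaternary C1 is too hindered to compete; no stereocentre is formed.

Step 7
Reactants: 11 α-ethoxy enone
Product: 13 dihydroxy methyl ketone ((9S)-C9–OH, C8(=O)–C7H3, C12 β-OH), via allylic alcohol enol ether 12 (not isolated)
Conditions: NaBH4, CeCl3·7H2O, MeOH, −78 °C; then 0.5 M HCl, THF, 0 °C
Reagents that add atoms: water, O
Why: Luche 1,2-reduction under Felkin–Anh control (hydride anti to quaternary C1, passing H10) should set the (9S)-carbinol, and the acidic work-up hydrolyses the enol ether to the methyl ketone.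

Step 8
Reactants: 13 dihydroxy methyl ketone
Product: 14 bis-TBS ether (C9–OTBS, C12–OTBS)
Conditions: TBSOTf, 2,6-lutidine, CH2Cl2, −78 → 0 °C
Reagents that add atoms: tert-butyldimethylsilyl triflate, CC(C)(C)[Si](C)(C)OS(=O)(=O)C(F)(F)F
Why: Standard silylation masks both secondary alcohols for the organometallic and thermal steps; the weak base leaves the ketone and C9 unchanged.

Step 9
Reactants: 14 bis-TBS ether
Product: 15 trans-decalin-2,8-dione (ring B closed: C2(=O)–C7H2–C8(=O)–C9(OTBS, β-axial); C15 β, H10 α)
Conditions: LiHMDS (2.2 equiv), THF, −78 → 0 °C; aq NH4Cl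
Reagents that add atoms: none
Why: In this intramolecular Claisen (Dieckmann-type) condensation the kinetic enolate of the methyl group (C7) acylates on the C2 ester in a 6-exo-trig closure, the trans C2/C9 arrangement gives the trans-decalin, and immediate deprotonation of the 1,3-dione protects C9 from epimerisation.

Step 10
Reactants: 15 trans-decalin-2,8-dione; 16 prop-2-yn-1-ol
Product: 17 C8 propargyl enol ether (C8(OCH2C≡CH)=C7H–C2(=O))
Conditions: PPh3, DIAD, THF, 0 °C → rt
Reagents that add atoms: none
Why: Mitsunobu O-alkylation of a cyclic 1,3-dione under neutral conditions should take place on the less hindered O8, leaving the neopentyl C2 carbonyl (next to quaternary C1) as the ketone.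

Step 11
Reactants: 17 C8 propargyl enol ether; 18 vinylmagnesium bromide
Product: 20 C2 tertiary TMS ether (vinyl = C3=C4 α-axial, OTMS β-equatorial), via C2 alkoxide 19 (not isolated)
Conditions: CeCl3, 18, THF, −78 °C; then TMSOTf, 2,6-lutidine, −78 → 0 °C
Reagents that add atoms: trimethylsilyl triflate, C[Si](C)(C)OS(=O)(=O)C(F)(F)F
Why: The weakly basic organocerium reagent (which spares the alkyne C–H) adds 1,2 to the vinylogous ester from the α face, anti to the axial C15 methyl, which sets C2, and in situ silylation avoids handling the acid-labile bis-allylic alcohol.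

Step 12
Reactants: 20 C2 tertiary TMS ether
Product: 22 bicyclo[8.4.0] silyl enol ether dienone (C2(OTMS)=C3 with C1 and C4 trans, C5=C16H2, (6Z)-C6=C7, C8 ketone), via allenyl ketone 21 (not isolated)
Conditions: toluene (0.005 M), BSA (0.2 equiv), BHT, base-washed sealed tube, 140 °C
Reagents that add atoms: none
Why: Proposed new method: heating first triggers the [3,3] propargyl Claisen shift of the C8 enol ether (C6–C7 formed on the α face, opposite the axial C15 and O9; O–C16 broken) to give allenyl ketone 21, in which the axial C2 vinyl and equatorial C7 allenyl groups are gauche, and 21 then undergoes a [3,3] siloxy-Cope shift through a chair transition state (C4–C5 formed at the central allene carbon, C2–C7 broken). The closest known reaction types are the thermal rearrangement of propargyl vinyl ethers to α-allenyl ketones and the oxy-Cope four-carbon ring expansion of 1,2-divinylcyclohexanols to cyclodec-5-enones, and the allene as second π component of such an expansion is the new element. The ten-membered ring C1–C10 is closed by sigmatropic enlargement of six-membered ring B rather than by end-to-end cyclisation, and turning the cumulated C5 into a 1,3-diene (roughly 10–12 kcal/mol, judged from 1,2- versus 1,3-butadiene) together with release of the syn-axial C15/C20/O9 strain should pay for the medium-ring strain that normally drives the neutral Cope shift backwards. No sp3 centre is created: with ring B locked as a chair the chair transition state places C1 pseudoequatorial and C8 pseudoaxial, which should give the enol ether with C1 and C4 trans and the C6=C7 bond Z, and it fixes the outward face of each double bond, the faces that carry O3, Cl6 and O7 in the target. The step needs periselectivity over the second 1,5-diene C4=C3–C2–C1–C14=C13, and this is secured because the C1–C2 bond is equatorial on ring A and lies near the nodal plane of the C13=C14 π bond, so only C2–C7 can break. Loss of Me3SiOH from the β-silyloxy ketone 21 is the side reaction to suppress, hence the neutral, acid-free, dilute conditions.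

Step 13
Reactants: 22 bicyclo[8.4.0] silyl enol ether dienone; 23 methyl propanoate
Product: 24 aldol adduct ((8R)-tertiary alcohol bearing (17R)-CH(CH3)CO2Me)
Conditions: 23, LDA, THF/DMPU, −78 °C; then 22, −78 °C; aq NH4Cl
Reagents that add atoms: none
Why: Kinetic 1,2-aldol addition of the lithium (Z)-O-enolate to the only free ketone should set C8 by the polar Felkin–Anh model (attack anti to the non-chelating C9–OTBS, passing H9) and C17 by the closed chair transition state (C9 side as the large, equatorial group, giving the syn relationship).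

Step 14
Reactants: 24 aldol adduct
Product: 26 α-hydroxy ketone ((3S)-OH, C2 ketone), via α-silyloxy ketone 25 (not isolated)
Conditions: DMDO (1.0 equiv), acetone/CH2Cl2, −78 °C; then citric acid, MeOH, 0 °C
Reagents that add atoms: dimethyldioxirane, CC1(C)OO1
Why: In this Rubottom oxidation the silyl enol ether is by far the most electron-rich alkene, and oxygen can reach the ring-trans C2=C3 bond only from its outward face (opposite the former C2–C7 bond), which corresponds to (3S).

Step 15
Reactants: 26 α-hydroxy ketone
Product: 27 2,3,8-triol ((2R,3S)-anti-diol)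
Conditions: Zn(BH4)2, Et2O, −30 °C; aq NH4Cl
Reagents that add atoms: none
Why: Chelation-controlled reduction of an α-hydroxy ketone (zinc bridging O2 and O3, hydride opposite C4) should give the anti-2,3-diol, i.e. (2R), and it leaves the ester untouched.

Step 16
Reactants: 27 2,3,8-triol
Product: 28 cis-6,7-epoxide (oxygen on the outward face, syn to the C8 hydroxyl)
Conditions: VO(acac)2 (5 mol %), t-BuOOH (1.1 equiv), toluene, 0 °C
Reagents that add atoms: tert-butyl hydroperoxide, CC(C)(C)OO
Why: In this vanadium-catalysed hydroxyl-directed epoxidation the allylic C8–OH sits inside (least A(1,3) strain with C5, O–C8–C7=C6 about 45°) with the ring bond C8–C9 anti to the incoming oxygen, so oxygen is delivered to the outward face of the Z-alkene and sets C7 and C6, while the non-allylic C5=C16 and C13=C14 bonds react more slowly.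

Step 17
Reactants: 28 cis-6,7-epoxide
Product: 30 chlorolactone ((6S)-Cl, (7R)-O, γ-lactone closed, C5=C16 kept), via chlorohydrin ester 29 (not isolated)
Conditions: HCl (1 M in Et2O, 1.2 equiv), CH2Cl2, −78 → −20 °C
Reagents that add atoms: hydrogen chloride, Cl
Why: In this syn hydrochlorination of a vinyl oxirane under ion-pair conditions in an apolar medium the allylic C6–O bond ionises, chloride collapses from the outward face that the oxygen leaves because the rear face is shielded across the ring (retention at C6, C7–O untouched), and the freed C7–OH lactonises on the methyl ester (5-exo-trig).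

Step 18
Reactants: 30 chlorolactone
Product: 31 pentaol (free OH at C2, C3, C8, C9, C12)
Conditions: HF·pyridine, pyridine/THF, 0 °C → rt
Reagents that add atoms: none
Why: Buffered fluoride desilylation removes both TBS groups without base, so the lactone, the allylic chloride and C17 are not endangered.

Step 19
Reactants: 31 pentaol
Product: 32 enone tetraol (C12 ketone, C13=C14)
Conditions: activated MnO2, CH2Cl2, rt
Reagents that add atoms: none
Why: Neutral MnO2 oxidation is selective for the only allylic alcohol (C12), so the enone appears without exposing the now epimerisable C11 to base.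

Step 20
Reactants: 32 enone tetraol
Product: 33 target CNP0391614.1
Conditions: Ac2O, pyridine, DMAP (5 mol %), CH2Cl2, 0 °C
Reagents that add atoms: acetic anhydride, CC(=O)OC(C)=O
Why: Acetylation of the three secondary alcohols (C2, C3, C9) should leave the hindered tertiary C8–OH free, and the weak base at low temperature keeps C11 and C17 intact.

## Compound list

1 | 2,2-dimethoxyacetaldehyde | COC(OC)C=O | starting material
2 | ethyl 2-(triphenylphosphoranylidene)propanoate | CCOC(=O)C(C)=P(c1ccccc1)(c1ccccc1)c1ccccc1 | starting material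
3 | ethyl (E)-4,4-dimethoxy-2-methylbut-2-enoate | CCOC(=O)/C(C)=C/C(OC)OC | intermediate
4 | ethyl (E)-2-methyl-4-oxobut-2-enoate | CCOC(=O)/C(C)=C/C=O | intermediate
5 | (E)-penta-1,3-diene | C=C/C=C/C | starting material
6 | ring-A aldehyde ester | CCOC(=O)[C@@]1(C)CC=C[C@H](C)[C@@H]1C=O | intermediate
7 | ring-A acid ester | CCOC(=O)[C@@]1(C)CC=C[C@H](C)[C@@H]1C(=O)O | intermediate
8 | phenylselenolactone | CCOC(=O)[C@@]1(C)C[C@@H]([Se]c3ccccc3)[C@@H]2OC(=O)[C@H]1[C@H]2C | intermediate
9 | unsaturated bicyclic lactone | CCOC(=O)[C@@]1(C)C=C[C@@H]2OC(=O)[C@H]1[C@H]2C | intermediate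
10 | ethyl vinyl ether | C=COCC | starting material
11 | α-ethoxy enone | CCOC(=O)[C@@]1(C)C=C[C@H](O)[C@H](C)[C@@H]1C(=O)C(=C)OCC | intermediate
12 | allylic alcohol enol ether | CCOC(=O)[C@@]1(C)C=C[C@H](O)[C@H](C)[C@@H]1[C@H](O)C(=C)OCC | intermediate
13 | dihydroxy methyl ketone | CCOC(=O)[C@@]1(C)C=C[C@H](O)[C@H](C)[C@@H]1[C@H](O)C(C)=O | intermediate
14 | bis-TBS ether | CCOC(=O)[C@@]1(C)C=C[C@H](O[Si](C)(C)C(C)(C)C)[C@H](C)[C@@H]1[C@H](O[Si](C)(C)C(C)(C)C)C(C)=O | intermediate
15 | trans-decalin-2,8-dione | C[C@]12C=C[C@H](O[Si](C)(C)C(C)(C)C)[C@H](C)[C@@H]1[C@H](O[Si](C)(C)C(C)(C)C)C(=O)CC2=O | intermediate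
16 | prop-2-yn-1-ol | C#CCO | starting material
17 | C8 propargyl enol ether | C[C@]12C=C[C@H](O[Si](C)(C)C(C)(C)C)[C@H](C)[C@@H]1[C@H](O[Si](C)(C)C(C)(C)C)C(OCC#C)=CC2=O | intermediate
18 | vinylmagnesium bromide | C=C[Mg]Br | starting material
19 | C2 alkoxide (drawn as bromomagnesium salt) | C[C@]12C=C[C@H](O[Si](C)(C)C(C)(C)C)[C@H](C)[C@@H]1[C@H](O[Si](C)(C)C(C)(C)C)C(OCC#C)=C[C@]2(C=C)O[Mg]Br | intermediate
20 | C2 tertiary TMS ether | C[C@]12C=C[C@H](O[Si](C)(C)C(C)(C)C)[C@H](C)[C@@H]1[C@H](O[Si](C)(C)C(C)(C)C)C(OCC#C)=C[C@]2(C=C)O[Si](C)(C)C | intermediate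
21 | allenyl ketone | C[C@]12C=C[C@H](O[Si](C)(C)C(C)(C)C)[C@H](C)[C@@H]1[C@H](O[Si](C)(C)C(C)(C)C)C(=O)[C@@H](C=C=C)[C@]2(C=C)O[Si](C)(C)C | intermediate
22 | bicyclo[8.4.0] silyl enol ether dienone | C=C1C/C=C(O[Si](C)(C)C)/[C@@]2(C)C=C[C@H](O[Si](C)(C)C(C)(C)C)[C@H](C)[C@@H]2[C@H](O[Si](C)(C)C(C)(C)C)C(=O)/C=C\1 | intermediate
23 | methyl propanoate | CCC(=O)OC | starting material
24 | aldol adduct | C=C1C/C=C(O[Si](C)(C)C)/[C@@]2(C)C=C[C@H](O[Si](C)(C)C(C)(C)C)[C@H](C)[C@@H]2[C@H](O[Si](C)(C)C(C)(C)C)[C@](O)([C@@H](C)C(=O)OC)/C=C\1 | intermediate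
25 | α-silyloxy ketone | C=C1C[C@H](O[Si](C)(C)C)C(=O)[C@@]2(C)C=C[C@H](O[Si](C)(C)C(C)(C)C)[C@H](C)[C@@H]2[C@H](O[Si](C)(C)C(C)(C)C)[C@](O)([C@@H](C)C(=O)OC)/C=C\1 | intermediate
26 | α-hydroxy ketone | C=C1C[C@H](O)C(=O)[C@@]2(C)C=C[C@H](O[Si](C)(C)C(C)(C)C)[C@H](C)[C@@H]2[C@H](O[Si](C)(C)C(C)(C)C)[C@](O)([C@@H](C)C(=O)OC)/C=C\1 | intermediate
27 | 2,3,8-triol | C=C1C[C@H](O)[C@H](O)[C@@]2(C)C=C[C@H](O[Si](C)(C)C(C)(C)C)[C@H](C)[C@@H]2[C@H](O[Si](C)(C)C(C)(C)C)[C@](O)([C@@H](C)C(=O)OC)/C=C\1 | intermediate
28 | cis-6,7-epoxide | C=C1C[C@H](O)[C@H](O)[C@@]2(C)C=C[C@H](O[Si](C)(C)C(C)(C)C)[C@H](C)[C@@H]2[C@H](O[Si](C)(C)C(C)(C)C)[C@](O)([C@@H](C)C(=O)OC)[C@H]3O[C@H]31 | intermediate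
29 | chlorohydrin ester | C=C1C[C@H](O)[C@H](O)[C@@]2(C)C=C[C@H](O[Si](C)(C)C(C)(C)C)[C@H](C)[C@@H]2[C@H](O[Si](C)(C)C(C)(C)C)[C@](O)([C@@H](C)C(=O)OC)[C@@H](O)[C@H]1Cl | intermediate
30 | chlorolactone | C=C1C[C@H](O)[C@H](O)[C@@]2(C)C=C[C@H](O[Si](C)(C)C(C)(C)C)[C@H](C)[C@@H]2[C@H](O[Si](C)(C)C(C)(C)C)[C@]2(O)[C@@H](C)C(=O)O[C@H]2[C@H]1Cl | intermediate
31 | pentaol | C=C1C[C@H](O)[C@H](O)[C@@]2(C)C=C[C@H](O)[C@H](C)[C@@H]2[C@H](O)[C@]2(O)[C@@H](C)C(=O)O[C@H]2[C@H]1Cl | intermediate
32 | enone tetraol | C=C1C[C@H](O)[C@H](O)[C@@]2(C)C=CC(=O)[C@H](C)[C@@H]2[C@H](O)[C@]2(O)[C@@H](C)C(=O)O[C@H]2[C@H]1Cl | intermediate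
33 | CNP0391614.1 | C=C1C[C@H](OC(C)=O)[C@H](OC(C)=O)[C@@]2(C)C=CC(=O)[C@H](C)[C@@H]2[C@H](OC(C)=O)[C@]2(O)[C@@H](C)C(=O)O[C@H]2[C@H]1Cl | target

## Step count and risks

Total step count: 20. Longest linear sequence: 20 (steps 1–20).

The three steps most likely to fail:

1. **Step 12 (labelled step).** What may go wrong: silanol may be lost from the β-silyloxy ketone stage, the Cope shift may be incomplete or reversible, or the chair-derived alkene geometry may erode.
   - The fallback closes the ring by metathesis at C6=C7 instead of by ring enlargement. It sets out from 15 and returns at 22.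
   - Silylation of 15 (TBSOTf, Et3N) should give the C8 silyl enol ether enone F1.
   - Addition of the organocerium reagent made from 5-iodo-3-methylidenepent-1-ene (t-BuLi, CeCl3) gives the tertiary alcohol F2.
   - K2CO3/MeOH cleaves the enol silyl ether, and the resulting aldolate opens by retro-aldol cleavage of C2–C7 to the seco diketone F3.
   - Kinetic deprotonation of the methyl ketone (LDA) and dimethyl(methylidene)ammonium iodide give the Mannich base F4.
   - Quaternisation (MeI) and elimination (DBU) give the vinyl ketone F5.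
   - Ene–diene ring-closing metathesis (second-generation ruthenium benzylidene catalyst, high dilution) gives the macrocyclic dienone diketone F6.
   - TMSOTf/Et3N, which can enolise C2 only towards C3, leads back to 22.

2. **Step 17.** What may go wrong: stereochemical fidelity may be lost through rear-side attack, the allylic system may transpose (chloride ending on C16), or the allylic silyl ether may be cleaved.
   - The fallback replaces front-side collapse by two SN2 inversions. It sets out from 28 and returns at 30.
   - MgBr2·OEt2 opens the epoxide at the allylic C6 with inversion, and the C7 alkoxide lactonises to the bromolactone F7.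
   - One equivalent of Bu4NCl (acetone, 0 °C) then displaces the far better leaving group with a second inversion to give 30.

3. **Step 3.** What may go wrong: the β,β-disubstituted enal may react slowly, and facial or endo selectivity with the catalyst may be poor.
   - The fallback uses auxiliary control. It sets out from 4 and returns at 7.
   - Pinnick oxidation of 4 gives the half-acid F8.
   - Activation as the mixed pivalic anhydride and coupling with lithiated (S)-4-benzyl-1,3-oxazolidin-2-one give the imide F9.
   - Et2AlCl-promoted Diels–Alder reaction with 5 proceeds through the chelated s-cis imide, with the diene approaching the face opposite the benzyl group and the imide carbonyl endo. It should give the adduct F10 with the same C1, C10 and C11 configuration.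
   - LiOOH removes the auxiliary to give 7.

Further compounds
F1 | step 12 | C8 silyl enol ether enone | C[C@]12C=C[C@H](O[Si](C)(C)C(C)(C)C)[C@H](C)[C@@H]1[C@H](O[Si](C)(C)C(C)(C)C)C(O[Si](C)(C)C(C)(C)C)=CC2=O
F2 | step 12 | tertiary alcohol with 3-methylidenepent-4-enyl chain on C2 | C[C@]12C=C[C@H](O[Si](C)(C)C(C)(C)C)[C@H](C)[C@@H]1[C@H](O[Si](C)(C)C(C)(C)C)C(O[Si](C)(C)C(C)(C)C)=C[C@@]2(O)CCC(=C)C=C
F3 | step 12 | seco diketone | C=CC(=C)CCC(=O)[C@@]1(C)C=C[C@H](O[Si](C)(C)C(C)(C)C)[C@H](C)[C@@H]1[C@H](O[Si](C)(C)C(C)(C)C)C(C)=O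
F4 | step 12 | Mannich base | C=CC(=C)CCC(=O)[C@@]1(C)C=C[C@H](O[Si](C)(C)C(C)(C)C)[C@H](C)[C@@H]1[C@H](O[Si](C)(C)C(C)(C)C)C(=O)CCN(C)C
F5 | step 12 | vinyl ketone | C=CC(=C)CCC(=O)[C@@]1(C)C=C[C@H](O[Si](C)(C)C(C)(C)C)[C@H](C)[C@@H]1[C@H](O[Si](C)(C)C(C)(C)C)C(=O)C=C
F6 | step 12 | macrocyclic dienone diketone | C=C1CCC(=O)[C@@]2(C)C=C[C@H](O[Si](C)(C)C(C)(C)C)[C@H](C)[C@@H]2[C@H](O[Si](C)(C)C(C)(C)C)C(=O)/C=C\1
F7 | step 17 | bromolactone (C6 inverted) | C=C1C[C@H](O)[C@H](O)[C@@]2(C)C=C[C@H](O[Si](C)(C)C(C)(C)C)[C@H](C)[C@@H]2[C@H](O[Si](C)(C)C(C)(C)C)[C@]2(O)[C@@H](C)C(=O)O[C@H]2[C@@H]1Br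
F8 | step 3 | (E)-4-ethoxy-3-methyl-4-oxobut-2-enoic acid | CCOC(=O)/C(C)=C/C(=O)O
F9 | step 3 | N-enoyl (S)-4-benzyloxazolidinone | CCOC(=O)/C(C)=C/C(=O)N1[C@@H](Cc2ccccc2)COC1=O
F10 | step 3 | Diels–Alder adduct imide | CCOC(=O)[C@@]1(C)CC=C[C@H](C)[C@@H]1C(=O)N1[C@@H](Cc2ccccc2)COC1=O
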